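**Retrosynthetic overview**
1. The dihydropyranone is closed last (step 6) from an open-chain 5,7,9,11-tetrahydroxy-3-oxo ester that is carried as two cyclic carbonates.
2. C3–C4 is cut to a primary iodide plus methyl malonyl chloride (radical nickel reductive acylation).
3. C12–C13, the key bond, is cut to a C2-symmetric diiodide plus oct-1-ene (radical nickel hydride hydroalkylation that differentiates the two identical termini).
4. The diiodide comes from a two-fold iodocarbonate cyclisation (both 1,3-dioxan-2-one rings formed together; C5 and C11 set syn) of the bis-Boc derivative of (4S,6S)-nona-1,8-diene-4,6-diol, itself made by two-directional allylation of propane-1,3-diol (C7/C9 anti).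
5. Ring order: two 1,3-dioxan-2-ones (step 3, removed in step 6), then the lactone (step 6).

Assumption: (S)-Cl,MeO-BIPHEP is taken as the ligand antipode that gives the (4S,6S)-diol; if the sense is opposite, the mirror-image ligand is used with no other change.

Atom labels C1–C20 refer to the target chain (C1 = lactone carbonyl, C5 = ring CH–O, C11 = carbinol bearing the nonyl group).

**Step 1**
Reactants: 1 propane-1,3-diol; 2 allyl acetate
Product: 3 (4S,6S)-nona-1,8-diene-4,6-diol
Conditions: [Ir(cod)Cl]2 (5 mol%), (S)-Cl,MeO-BIPHEP (10 mol%), 4-chloro-3-nitrobenzoic acid (20 mol%), Cs2CO3 (40 mol%), 2 (10 equiv), 1,4-dioxane, 90 °C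
Reagents that add atoms: none
Why: Krische two-directional transfer-hydrogenative carbonyl allylation; the iridium catalyst dehydrogenates each CH2OH and adds allyl under catalyst control, so C7 and C9 are set with the same sense and the C2-symmetric anti diol forms in high ee, the minor enantiomer being drained into the meso isomer.

**Step 2**
Reactants: 3 (4S,6S)-nona-1,8-diene-4,6-diol
Product: 5 di-tert-butyl (4S,6S)-nona-1,8-diene-4,6-diyl dicarbonate, via dilithium dialkoxide 4 (not isolated)
Conditions: n-BuLi (2.1 equiv), THF, −78 °C; then Boc2O (3 equiv), −78 → 0 °C; aqueous work-up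
Reagents that add atoms: di-tert-butyl dicarbonate, CC(C)(C)OC(=O)OC(=O)OC(C)(C)C
Why: Double O-acylation of the dialkoxide by excess Boc2O at low temperature outruns intramolecular attack on the hindered tert-butyl carbonate (which would give a cyclic carbonate, as Boc2O/DMAP does with 1,3-diols); no stereocentre is touched.

**Step 3**
Reactants: 5 di-tert-butyl (4S,6S)-nona-1,8-diene-4,6-diyl dicarbonate
Product: 6 4,4'-methylenebis[(4R,6R)-6-(iodomethyl)-1,3-dioxan-2-one]
Conditions: IBr (2.5 equiv), PhMe, −85 °C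
Reagents that add atoms: iodine monobromide, IBr
Why: Bartlett–Smith iodocarbonate cyclisation; each Boc carbonyl oxygen opens the iodonium ion of its own allyl group 6-exo through a chair with both substituents equatorial, setting C5 and C11 cis (1,3-syn) to C7 and C9, with tert-butyl lost as tert-butyl bromide.

**Step 4 (key step)**
Reactants: 6 4,4'-methylenebis[(4R,6R)-6-(iodomethyl)-1,3-dioxan-2-one]; 7 oct-1-ene
Product: 8 (4R,6R)-6-(iodomethyl)-4-{[(4S,6S)-6-nonyl-2-oxo-1,3-dioxan-4-yl]methyl}-1,3-dioxan-2-one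
Conditions: 7 (0.7 equiv), NiBr2·diglyme (10 mol%), iPr-PyBox (12 mol%), (EtO)2MeSiH (0.9 equiv), Na2CO3 (1.5 equiv), DMA, 25 °C; unreacted 6 recovered and recycled
Reagents that add atoms: none
Why: Nickel-hydride reductive olefin hydroalkylation; Ni–H adds anti-Markovnikov to oct-1-ene while the C–I bond is cleaved by halogen abstraction to a primary alkyl radical that is captured at nickel and reductively eliminated to form C12–C13; because 6 is C2-symmetric either iodide gives the same mono-product (about 45% expected, statistical, with octene limiting), and no stereocentre is involved.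

**Step 5**
Reactants: 8 (4R,6R)-6-(iodomethyl)-4-{[(4S,6S)-6-nonyl-2-oxo-1,3-dioxan-4-yl]methyl}-1,3-dioxan-2-one; 9 methyl 3-chloro-3-oxopropanoate
Product: 10 methyl 4-[(4R,6R)-6-{[(4S,6S)-6-nonyl-2-oxo-1,3-dioxan-4-yl]methyl}-2-oxo-1,3-dioxan-4-yl]-3-oxobutanoate
Conditions: 9 (1.5 equiv), NiCl2·glyme (10 mol%), 4,4'-di-tert-butyl-2,2'-bipyridine (11 mol%), Mn powder (3 equiv), DMA, 0 °C → rt
Reagents that add atoms: none
Why: Weix-type nickel-catalysed cross-electrophile (reductive) acylation; the acid chloride adds to low-valent nickel, the alkyl radical from the iodide is captured by the acylnickel species and reductive elimination forms the C3–C4 ketone bond, the radical being trapped before a β-oxygenated organometallic could eliminate; no stereocentre is involved.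

**Step 6**
Reactants: 10 methyl 4-[(4R,6R)-6-{[(4S,6S)-6-nonyl-2-oxo-1,3-dioxan-4-yl]methyl}-2-oxo-1,3-dioxan-4-yl]-3-oxobutanoate
Product: 13 (6R)-4-hydroxy-6-[(2R,4S,6S)-2,4,6-trihydroxypentadecyl]-5,6-dihydro-2H-pyran-2-one, via tetraol keto ester 11 (not isolated), via potassium enolate 12 (not isolated)
Conditions: K2CO3 (2 equiv), MeOH, 0 °C → rt; then 1 M HCl to pH 3
Reagents that add atoms: none
Why: Methanolysis of both six-membered cyclic carbonates frees the four hydroxyls, the C5 hydroxyl lactonises onto the methyl ester of the δ-hydroxy β-keto ester (driven by formation of the stabilised enolate), and acidification gives the enol lactone; the four stereocentres are untouched.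

**Compound list**
1 | propane-1,3-diol | OCCCO | starting material
2 | allyl acetate (prop-2-en-1-yl acetate) | CC(=O)OCC=C | starting material
3 | (4S,6S)-nona-1,8-diene-4,6-diol | C=CC[C@H](O)C[C@@H](O)CC=C | intermediate
4 | dilithium (4S,6S)-nona-1,8-diene-4,6-diolate | C=CC[C@H]([O-])C[C@@H]([O-])CC=C.[Li+].[Li+] | intermediate (not isolated)
5 | di-tert-butyl (4S,6S)-nona-1,8-diene-4,6-diyl dicarbonate | C=CC[C@H](OC(=O)OC(C)(C)C)C[C@@H](OC(=O)OC(C)(C)C)CC=C | intermediate
6 | 4,4'-methylenebis[(4R,6R)-6-(iodomethyl)-1,3-dioxan-2-one] | IC[C@H]1C[C@@H](C[C@@H]2C[C@H](CI)OC(=O)O2)OC(=O)O1 | intermediate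
7 | oct-1-ene | CCCCCCC=C | starting material
8 | (4R,6R)-6-(iodomethyl)-4-{[(4S,6S)-6-nonyl-2-oxo-1,3-dioxan-4-yl]methyl}-1,3-dioxan-2-one | CCCCCCCCC[C@H]1C[C@@H](C[C@@H]2C[C@H](CI)OC(=O)O2)OC(=O)O1 | intermediate
9 | methyl 3-chloro-3-oxopropanoate (methyl malonyl chloride) | COC(=O)CC(Cl)=O | starting material
10 | methyl 4-[(4R,6R)-6-{[(4S,6S)-6-nonyl-2-oxo-1,3-dioxan-4-yl]methyl}-2-oxo-1,3-dioxan-4-yl]-3-oxobutanoate | CCCCCCCCC[C@H]1C[C@@H](C[C@@H]2C[C@H](CC(=O)CC(=O)OC)OC(=O)O2)OC(=O)O1 | intermediate
11 | methyl (5R,7R,9S,11S)-5,7,9,11-tetrahydroxy-3-oxoicosanoate | CCCCCCCCC[C@H](O)C[C@H](O)C[C@@H](O)C[C@@H](O)CC(=O)CC(=O)OC | intermediate (not isolated)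
12 | potassium (6R)-2-oxo-6-[(2R,4S,6S)-2,4,6-trihydroxypentadecyl]-5,6-dihydro-2H-pyran-4-olate | CCCCCCCCC[C@H](O)C[C@H](O)C[C@@H](O)C[C@@H]1CC([O-])=CC(=O)O1.[K+] | intermediate (not isolated)
13 | (6R)-4-hydroxy-6-[(2R,4S,6S)-2,4,6-trihydroxypentadecyl]-5,6-dihydro-2H-pyran-2-one | CCCCCCCCC[C@H](O)C[C@H](O)C[C@@H](O)C[C@@H]1CC(O)=CC(=O)O1 | target

**Step count**
Total steps: 6. Longest linear sequence: 6 (from propane-1,3-diol).

**Steps most likely to fail, with fallbacks**

Step 5 is the most exposed. Methyl malonyl chloride has acidic α-hydrogens and can form a ketene, the β-keto ester product can bind the catalyst, and the iodide is β-oxygenated. The fallback sets out from 8 and comes back at 10, and makes C3–C4 by a Giese-type radical addition instead. Iodide 8 with (TMS)3SiH and AIBN and excess methyl propiolate in benzene at 80 °C gives methyl (2E)-4-[(4S,6S)-6-{[(4S,6S)-6-nonyl-2-oxo-1,3-dioxan-4-yl]methyl}-2-oxo-1,3-dioxan-4-yl]but-2-enoate F4 (E/Z mixture, both usable). Tsuji–Wacker oxidation of F4 (Na2PdCl4 cat., t-BuOOH, AcOH/i-PrOH, 50 °C) puts the ketone on the β-carbon and gives 10.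

Step 4 is next. The yield is statistical at best, and the β-carbonato iodide may be reduced or eliminated rather than coupled under nickel hydride conditions. The fallback sets out from 6 and 7 and comes back at 8, delivering the octyl group as a preformed organozinc in a two-component radical Negishi coupling. Oct-1-ene 7 is hydroborated with Et2BH to diethyl(octyl)borane F1, boron–zinc exchange with Et2Zn gives dioctylzinc F2, and ZnBr2 in DMA converts this to octylzinc bromide F3. F3 (0.7 equiv) is then coupled with 6 under Ni(cod)2/s-Bu-PyBox in DMA at room temperature, where the iodide is again engaged as an alkyl radical, to give 8.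

Step 6 is third. In base the C5 carbonate sits β to the C3 ketone, so E1cB elimination or retro-aldol cleavage could compete with carbonate methanolysis. The fallback sets out from 10 and comes back at 13, masking the ketone before any base is used. HC(OMe)3 with catalytic H2SO4 in MeOH converts 10 into methyl (2E)-3-methoxy-4-[(4R,6R)-6-{[(4S,6S)-6-nonyl-2-oxo-1,3-dioxan-4-yl]methyl}-2-oxo-1,3-dioxan-4-yl]but-2-enoate F5, in which the ester is cis to C4. K2CO3/MeOH then removes both carbonates and closes the ring to (6R)-4-methoxy-6-[(2R,4S,6S)-2,4,6-trihydroxypentadecyl]-5,6-dihydro-2H-pyran-2-one F6. Hydrolysis of the enol ether of F6 with aqueous HCl in THF at 40–60 °C gives 13.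

**Further compounds**
F1 | step 4 | diethyl(octyl)borane | CCCCCCCCB(CC)CC
F2 | step 4 | dioctylzinc | CCCCCCCC[Zn]CCCCCCCC
F3 | step 4 | octylzinc bromide | CCCCCCCC[Zn]Br
F4 | step 5 | methyl (2E)-4-[(4S,6S)-6-{[(4S,6S)-6-nonyl-2-oxo-1,3-dioxan-4-yl]methyl}-2-oxo-1,3-dioxan-4-yl]but-2-enoate | CCCCCCCCC[C@H]1C[C@@H](C[C@@H]2C[C@H](C/C=C/C(=O)OC)OC(=O)O2)OC(=O)O1
F5 | step 6 | methyl (2E)-3-methoxy-4-[(4R,6R)-6-{[(4S,6S)-6-nonyl-2-oxo-1,3-dioxan-4-yl]methyl}-2-oxo-1,3-dioxan-4-yl]but-2-enoate | CCCCCCCCC[C@H]1C[C@@H](C[C@@H]2C[C@H](C/C(OC)=C\C(=O)OC)OC(=O)O2)OC(=O)O1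
F6 | step 6 | (6R)-4-methoxy-6-[(2R,4S,6S)-2,4,6-trihydroxypentadecyl]-5,6-dihydro-2H-pyran-2-one | CCCCCCCCC[C@H](O)C[C@H](O)C[C@@H](O)C[C@@H]1CC(OC)=CC(=O)O1
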